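**Strategy.** The cyclohexane is cut at C2–C3 and C5–C6 (C1 carries the side chain, C3 the chlorine, C4 the methyl carbinol, C5 the free carbinol, C6 the ring angelate). This is a [3+3] union of an acetone-type C3–C4–C5 unit with an acrolein-type C2–C1–C6 unit. The key step is a decarboxylative Michael/aldol annulation of 4-(PMB-oxy)-3-oxobutanoic acid with 4,4-dimethoxy-2-methylidenebutanal; it forms both bonds and the ring in one operation. It exploits C4 as a latent ketone flanked by two nucleophilic carbons and C2 as an unsubstituted β-carbon. The C4 ketone then becomes the C3=C4 methyl alkene, the handle for hydroxyl-directed epoxidation and chloride opening.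

Key step: step 5

Remark: ring atoms are cited by the target-ring numbering above (systematic names in the list use their own locants); the annulation is not enantioselective, so 7–16 are racemates (drawn as the enantiomer carried on), and the absolute configuration is secured at step 12 by reagent-controlled allylboration and separation of the two resulting diastereomers.

Step 1
Reactants: 1 methyl 4,4-dimethoxybutanoate
Product: 2 4,4-dimethoxybutanal
Conditions: i-Bu2AlH (1.05 equiv), CH2Cl2, −78 °C; aq. KNaC4H4O6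
Reagents that add atoms: none
Why: Partial reduction of the ester stops at the aluminium hemiacetal at −78 °C and should release the aldehyde on work-up (ester-to-aldehyde reduction with a dialkylaluminium hydride); no stereocenter is formed.

Step 2
Reactants: 2 4,4-dimethoxybutanal
Product: 3 4,4-dimethoxy-2-methylidenebutanal
Conditions: Eschenmoser's salt (1.5 equiv), Et3N, CH2Cl2, 25 °C
Reagents that add atoms: dimethyl(methylidene)ammonium iodide, C=[N+](C)C.[I-]
Why: Mannich aminomethylation of the aldehyde followed by β-elimination of dimethylamine (Mannich α-methylenation) should give the 2-substituted acrolein under anhydrous conditions that spare the acetal; no stereocenter is formed.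

Step 3
Reactants: 4 ethyl 4-chloro-3-oxobutanoate
Product: 5 ethyl 4-[(4-methoxybenzyl)oxy]-3-oxobutanoate
Conditions: 4-MeOC6H4CH2OH, NaH (2.2 equiv), THF, 0 → 25 °C; aq. NH4Cl
Reagents that add atoms: 4-methoxybenzyl alcohol, COc1ccc(CO)cc1
Why: Williamson ether synthesis, in which the sodium alkoxide displaces chloride from the γ-chloro-β-keto ester held as its enolate; no stereocenter is formed.

Step 4
Reactants: 5 ethyl 4-[(4-methoxybenzyl)oxy]-3-oxobutanoate
Product: 6 4-[(4-methoxybenzyl)oxy]-3-oxobutanoic acid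
Conditions: LiOH (1.1 equiv), THF/H2O, 0 °C; cold aq. HCl to pH 3; used at once
Reagents that add atoms: lithium hydroxide, [Li+].[OH-]
Why: Ester saponification at 0 °C and cold acidification should give the β-keto acid, which is used before it can decarboxylate; no stereocenter is formed.

Step 5
Reactants: 6 4-[(4-methoxybenzyl)oxy]-3-oxobutanoic acid; 3 4,4-dimethoxy-2-methylidenebutanal
Product: 9 rac-(2,4-cis)-4-(2,2-dimethoxyethyl)-3-hydroxy-2-[(4-methoxybenzyl)oxy]cyclohexan-1-one (both C3 epimers), via Michael adduct acid 7 (not isolated), via keto aldehyde 8 (not isolated)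
Conditions: MgBr2·OEt2 (1.1 equiv), Et3N (2.5 equiv), THF, 0 → 25 °C; then DBU (0.3 equiv), 25 °C; aq. NH4Cl
Reagents that add atoms: none
Why: The magnesium-chelated enolate of 6 adds through its carboxyl-bearing carbon to the unsubstituted β-carbon of 3 (C2–C3 bond), adduct 7 loses CO2 to give keto aldehyde 8, and the ketone then enolises toward the PMBO-bearing carbon and closes onto the aldehyde (C5–C6 bond). The closest known reaction type is the Robinson-type decarboxylative Michael/aldol [3+3] annulation of β-keto acids or γ-substituted β-keto esters with enals. The only ring formed is the cyclohexanone, closed by a 6-(enolendo)-exo-trig aldol after an intermolecular Michael addition. C1 is set under thermodynamic control (the aldehyde α-carbon and, through retro-aldol, the whole ketol equilibrate, so the side chain ends equatorial); C5 is set by equilibration of the α-alkoxy ketone to the equatorial PMBO epimer, 1,3-cis to the side chain; C6 is not controlled here, and both carbinol epimers are carried to step 8, where they converge. The step needs C–C formation at C3 before any aldol and ring closure from C5 only: the carboxyl group makes C3 the sole soft nucleophilic site and is lost in the same operation, and after decarboxylation an aldol from C3 would give a four-membered ring, so only C5 can close.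

Step 6
Reactants: 9 rac-(2,4-cis)-4-(2,2-dimethoxyethyl)-3-hydroxy-2-[(4-methoxybenzyl)oxy]cyclohexan-1-one
Product: 10 rac-(4,6-cis)-4-(2,2-dimethoxyethyl)-5-hydroxy-6-[(4-methoxybenzyl)oxy]cyclohex-1-en-1-yl trifluoromethanesulfonate (both carbinol epimers)
Conditions: LiN(SiMe3)2 (2.2 equiv), THF, −78 °C; Comins' reagent (1.1 equiv), −78 → −40 °C; aq. NH4Cl
Reagents that add atoms: N-(5-chloropyridin-2-yl)-bis(trifluoromethanesulfonyl)imide (Comins' reagent), FC(F)(F)S(=O)(=O)N(c1ccc(Cl)cn1)S(=O)(=O)C(F)(F)F
Why: Kinetic deprotonation at the unhindered C3 methylene (the α-alkoxy C5–H next to the C6 alkoxide is slower) and O-sulfonylation of the enolate should give the C3=C4 enol triflate (kinetic enol triflate formation); no stereocenter is created and C5 is untouched.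

Step 7
Reactants: 10 rac-enol triflate
Product: 11 rac-(2,6-cis)-6-(2,2-dimethoxyethyl)-2-[(4-methoxybenzyl)oxy]-3-methylcyclohex-3-en-1-ol (both C1 epimers)
Conditions: MeMgBr (3 equiv), Fe(acac)3 (5 mol%), THF/NMP, −20 → 0 °C
Reagents that add atoms: methylmagnesium bromide, C[Mg]Br
Why: Iron-catalysed cross-coupling of the alkenyl triflate with the Grignard reagent (Kochi–Fürstner coupling) should install the C4 methyl group with the double bond held at C3=C4, the hydroxyl riding as its magnesium alkoxide; no stereocenter is created.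

Step 8
Reactants: 11 rac-(2,6-cis)-6-(2,2-dimethoxyethyl)-2-[(4-methoxybenzyl)oxy]-3-methylcyclohex-3-en-1-ol
Product: 12 rac-(2,6-cis)-6-(2,2-dimethoxyethyl)-2-[(4-methoxybenzyl)oxy]-3-methylcyclohex-3-en-1-one
Conditions: Dess–Martin periodinane, NaHCO3, CH2Cl2, 0 °C; used crude
Reagents that add atoms: none
Why: Dess–Martin oxidation under buffered, non-basic conditions should convert both C6 epimers into one β,γ-unsaturated ketone without moving the double bond into conjugation; the C6 center is erased, C1 and C5 stay.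

Step 9
Reactants: 12 rac-(2,6-cis)-ketone
Product: 13 rac-all-cis-6-(2,2-dimethoxyethyl)-2-[(4-methoxybenzyl)oxy]-3-methylcyclohex-3-en-1-ol
Conditions: LiBH(s-Bu)3 (1.2 equiv), THF, −78 °C; aq. NH4Cl
Reagents that add atoms: none
Why: The bulky trialkylborohydride should attack the ketone, flanked by two equatorial substituents, from the equatorial direction and give the axial C6 alcohol cis to both neighbours (substrate-controlled hydride reduction).

Step 10
Reactants: 13 rac-all-cis alcohol
Product: 14 rac-all-cis-6-(2,2-dimethoxyethyl)-2-[(4-methoxybenzyl)oxy]-3-methylcyclohex-3-en-1-yl (Z)-2-methylbut-2-enoate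
Conditions: angelic acid, 2,4,6-trichlorobenzoyl chloride, Et3N, toluene, 25 °C; then 13, 80 °C
Reagents that add atoms: angelic acid, OC(=O)/C(C)=C\C
Why: Yamaguchi-type esterification through the mixed trichlorobenzoic anhydride should acylate the hindered axial hydroxyl without base-induced Z-to-E isomerisation of the angeloyl group; O-acylation leaves all stereocenters unchanged.

Step 11
Reactants: 14 rac-all-cis angelate acetal
Product: 16 rac-all-cis-2-[(4-methoxybenzyl)oxy]-3-methyl-6-(3-oxoprop-1-en-2-yl)cyclohex-3-en-1-yl (Z)-2-methylbut-2-enoate, via aldehyde 15 (not isolated)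
Conditions: PPTS, acetone/H2O, 50 °C; then 37% aq. CH2O, pyrrolidine (10 mol%), EtCO2H (10 mol%), i-PrOH, 45 °C
Reagents that add atoms: water, O; formaldehyde, C=O
Why: Acid-catalysed acetal hydrolysis followed by amine/acid-catalysed Mannich condensation with formaldehyde (α-methylenation of aldehydes) should give the 2-substituted acrolein that carries the side-chain methylidene; no stereocenter changes.

Step 12
Reactants: 16 rac-all-cis enal
Product: 17 all-cis-6-[(3S)-3-hydroxyhexa-1,5-dien-2-yl]-2-[(4-methoxybenzyl)oxy]-3-methylcyclohex-3-en-1-yl (Z)-2-methylbut-2-enoate, single stereoisomer with the ring configuration of 23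
Conditions: (−)-Ipc2B(allyl) (1.3 equiv), Et2O, −78 °C; HOCH2CH2NH2; chromatographic separation of the two diastereomers
Reagents that add atoms: (−)-B-allyldiisopinocampheylborane, C=CCB(C1CC2CC(C1C)C2(C)C)C1CC2CC(C1C)C2(C)C
Why: Brown allylboration through a chair-like six-membered transition state should deliver the allyl group to the Si face of the aldehyde under reagent control and set C2′ as (S); the two enantiomers of 16 thereby become diastereomers, and the one with the target ring configuration is kept.

Step 13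
Reactants: 17 homoallylic alcohol
Product: 18 all-cis-6-[(3S)-3-hydroxy-6-methylhepta-1,5-dien-2-yl]-2-[(4-methoxybenzyl)oxy]-3-methylcyclohex-3-en-1-yl (Z)-2-methylbut-2-enoate
Conditions: second-generation Grubbs catalyst (5 mol%), 2-methylbut-2-ene/CH2Cl2, 40 °C
Reagents that add atoms: 2-methylbut-2-ene, CC=C(C)C
Why: Olefin cross-metathesis of the monosubstituted alkene with excess 2-methylbut-2-ene should give the prenyl terminus, the 1,1-disubstituted, ring and angelate double bonds being too hindered or electron-poor to take part; no stereocenter changes.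

Step 14
Reactants: 18 prenyl alcohol
Product: 19 all-cis-2-[(4-methoxybenzyl)oxy]-3-methyl-6-[(3S)-6-methyl-3-{[(Z)-2-methylbut-2-enoyl]oxy}hepta-1,5-dien-2-yl]cyclohex-3-en-1-yl (Z)-2-methylbut-2-enoate
Conditions: angelic acid, 2,4,6-trichlorobenzoyl chloride, Et3N, toluene, 25 °C; then 18, 60 °C
Reagents that add atoms: angelic acid, OC(=O)/C(C)=C\C
Why: The same Yamaguchi-type mixed-anhydride esterification should acylate the allylic C2′ hydroxyl with retention of configuration and of the Z geometry of the acid.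

Step 15
Reactants: 19 bis-angelate PMB ether
Product: 20 all-cis-2-hydroxy-3-methyl-6-[(3S)-6-methyl-3-{[(Z)-2-methylbut-2-enoyl]oxy}hepta-1,5-dien-2-yl]cyclohex-3-en-1-yl (Z)-2-methylbut-2-enoate
Conditions: DDQ (1.3 equiv), CH2Cl2/pH 7 buffer, 0 °C
Reagents that add atoms: none
Why: Oxidative cleavage of the 4-methoxybenzyl ether by benzylic hydride abstraction (DDQ deprotection) should free the allylic C5 hydroxyl and leave esters and alkenes untouched.

Step 16
Reactants: 20 allylic alcohol
Product: 21 the 3,4-epoxide of 20 on the face of the C5 hydroxyl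
Conditions: VO(acac)2 (5 mol%), t-BuOOH, CH2Cl2, 0 → 25 °C
Reagents that add atoms: tert-butyl hydroperoxide, CC(C)(C)OO
Why: Hydroxyl-directed vanadium-catalysed epoxidation should deliver oxygen to C3=C4 on the face of the C5 hydroxyl, setting C3 and C4, and ignore the three alkenes that have no directing hydroxyl.

Step 17
Reactants: 21 epoxy alcohol
Product: 22 the 3-chloro-4,5-diol (ring as in 23) with the prenyl side chain
Conditions: Ti(OiPr)4 (1.5 equiv), Et2NH2Cl (2 equiv), CH2Cl2, 0 → 25 °C
Reagents that add atoms: diethylammonium chloride, CC[NH2+]CC.[Cl-]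
Why: Titanium-chelated opening of the 2,3-epoxy alcohol should direct chloride to the secondary C3, remote from the hydroxyl, with inversion in a trans-diaxial opening, giving the C3 chloride trans to the tertiary C4 hydroxyl.

Step 18
Reactants: 22 chlorohydrin
Product: 23 CNP0333703.2
Conditions: ent-Shi ketone (L-fructose-derived, 0.5 equiv), KHSO5 (as 2KHSO5·KHSO4·K2SO4), NaHCO3, MeCN/H2O, pH 8, 0 °C
Reagents that add atoms: potassium peroxymonosulfate, [K+].[O-]S(=O)(=O)OO
Why: Shi epoxidation: the chiral dioxirane should epoxidise the electron-rich trisubstituted prenyl alkene through a spiro transition state under reagent control to the (4′S) epoxide, while the 1,1-disubstituted and ester-conjugated alkenes react far more slowly and the near-neutral buffer spares the chlorohydrin.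

**Compound list**

1 | methyl 4,4-dimethoxybutanoate | COC(OC)CCC(=O)OC | starting material
2 | 4,4-dimethoxybutanal | COC(OC)CCC=O | intermediate
3 | 4,4-dimethoxy-2-methylidenebutanal | COC(OC)CC(=C)C=O | intermediate
4 | ethyl 4-chloro-3-oxobutanoate | CCOC(=O)CC(=O)CCl | starting material
5 | ethyl 4-[(4-methoxybenzyl)oxy]-3-oxobutanoate | CCOC(=O)CC(=O)COCc1ccc(OC)cc1 | intermediate
6 | 4-[(4-methoxybenzyl)oxy]-3-oxobutanoic acid | OC(=O)CC(=O)COCc1ccc(OC)cc1 | intermediate
7 | 2-(2-formyl-4,4-dimethoxybutyl)-4-[(4-methoxybenzyl)oxy]-3-oxobutanoic acid (Michael adduct acid, stereocenters unassigned) | COC(OC)CC(C=O)CC(C(=O)O)C(=O)COCc1ccc(OC)cc1 | intermediate (not isolated)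
8 | 2-(2,2-dimethoxyethyl)-6-[(4-methoxybenzyl)oxy]-5-oxohexanal (racemic keto aldehyde) | COC(OC)CC(C=O)CCC(=O)COCc1ccc(OC)cc1 | intermediate (not isolated)
9 | rac-(2,4-cis)-4-(2,2-dimethoxyethyl)-3-hydroxy-2-[(4-methoxybenzyl)oxy]cyclohexan-1-one, both C3 epimers | COC(OC)C[C@H]1CCC(=O)[C@@H](OCc2ccc(OC)cc2)C1O | intermediate
10 | rac-(4,6-cis)-4-(2,2-dimethoxyethyl)-5-hydroxy-6-[(4-methoxybenzyl)oxy]cyclohex-1-en-1-yl trifluoromethanesulfonate, both C5 epimers | COC(OC)C[C@H]1CC=C(OS(=O)(=O)C(F)(F)F)[C@@H](OCc2ccc(OC)cc2)C1O | intermediate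
11 | rac-(2,6-cis)-6-(2,2-dimethoxyethyl)-2-[(4-methoxybenzyl)oxy]-3-methylcyclohex-3-en-1-ol, both C1 epimers | COC(OC)C[C@H]1CC=C(C)[C@@H](OCc2ccc(OC)cc2)C1O | intermediate
12 | rac-(2,6-cis)-6-(2,2-dimethoxyethyl)-2-[(4-methoxybenzyl)oxy]-3-methylcyclohex-3-en-1-one | COC(OC)C[C@H]1CC=C(C)[C@@H](OCc2ccc(OC)cc2)C1=O | intermediate
13 | rac-(1,2-cis,1,6-cis)-6-(2,2-dimethoxyethyl)-2-[(4-methoxybenzyl)oxy]-3-methylcyclohex-3-en-1-ol (all-cis) | COC(OC)C[C@H]1CC=C(C)[C@@H](OCc2ccc(OC)cc2)[C@H]1O | intermediate
14 | rac-all-cis-6-(2,2-dimethoxyethyl)-2-[(4-methoxybenzyl)oxy]-3-methylcyclohex-3-en-1-yl (Z)-2-methylbut-2-enoate | COC(OC)C[C@H]1CC=C(C)[C@@H](OCc2ccc(OC)cc2)[C@H]1OC(=O)/C(C)=C\C | intermediate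
15 | rac-all-cis-2-[(4-methoxybenzyl)oxy]-3-methyl-6-(2-oxoethyl)cyclohex-3-en-1-yl (Z)-2-methylbut-2-enoate | O=CC[C@H]1CC=C(C)[C@@H](OCc2ccc(OC)cc2)[C@H]1OC(=O)/C(C)=C\C | intermediate (not isolated)
16 | rac-all-cis-2-[(4-methoxybenzyl)oxy]-3-methyl-6-(3-oxoprop-1-en-2-yl)cyclohex-3-en-1-yl (Z)-2-methylbut-2-enoate | C=C(C=O)[C@H]1CC=C(C)[C@@H](OCc2ccc(OC)cc2)[C@H]1OC(=O)/C(C)=C\C | intermediate
17 | all-cis-6-[(3S)-3-hydroxyhexa-1,5-dien-2-yl]-2-[(4-methoxybenzyl)oxy]-3-methylcyclohex-3-en-1-yl (Z)-2-methylbut-2-enoate, ring configuration as in 23 | C=C([C@H](CC=C)O)[C@H]1CC=C(C)[C@@H](OCc2ccc(OC)cc2)[C@H]1OC(=O)/C(C)=C\C | intermediate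
18 | all-cis-6-[(3S)-3-hydroxy-6-methylhepta-1,5-dien-2-yl]-2-[(4-methoxybenzyl)oxy]-3-methylcyclohex-3-en-1-yl (Z)-2-methylbut-2-enoate, ring configuration as in 23 | C=C([C@H](CC=C(C)C)O)[C@H]1CC=C(C)[C@@H](OCc2ccc(OC)cc2)[C@H]1OC(=O)/C(C)=C\C | intermediate
19 | all-cis-2-[(4-methoxybenzyl)oxy]-3-methyl-6-[(3S)-6-methyl-3-{[(Z)-2-methylbut-2-enoyl]oxy}hepta-1,5-dien-2-yl]cyclohex-3-en-1-yl (Z)-2-methylbut-2-enoate | C=C([C@H](CC=C(C)C)OC(=O)/C(C)=C\C)[C@H]1CC=C(C)[C@@H](OCc2ccc(OC)cc2)[C@H]1OC(=O)/C(C)=C\C | intermediate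
20 | all-cis-2-hydroxy-3-methyl-6-[(3S)-6-methyl-3-{[(Z)-2-methylbut-2-enoyl]oxy}hepta-1,5-dien-2-yl]cyclohex-3-en-1-yl (Z)-2-methylbut-2-enoate | C=C([C@H](CC=C(C)C)OC(=O)/C(C)=C\C)[C@H]1CC=C(C)[C@@H](O)[C@H]1OC(=O)/C(C)=C\C | intermediate
21 | 3,4-epoxide of 20, epoxide oxygen cis to the C5 hydroxyl, the C6 ester oxygen and the side chain | C=C([C@H](CC=C(C)C)OC(=O)/C(C)=C\C)[C@H]1C[C@H]2O[C@@]2(C)[C@@H](O)[C@H]1OC(=O)/C(C)=C\C | intermediate
22 | chlorohydrin with the ring of 23 [C1 (R), C3 (S), C4 (S), C5 (S), C6 (S)] and the (2′S) prenyl side chain, both hydroxyls esterified as in 23 | C=C([C@H](CC=C(C)C)OC(=O)/C(C)=C\C)[C@H]1C[C@H](Cl)[C@@](C)(O)[C@@H](O)[C@H]1OC(=O)/C(C)=C\C | intermediate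
23 | CNP0333703.2: ring C1 (R), C3 (S, Cl), C4 (S, CH3/OH), C5 (S, OH), C6 (S, O-angeloyl); side chain 1′-methylidene, C2′ (S, O-angeloyl), C4′ (S) 3,3-dimethyloxirane | C=C([C@H](C[C@@H]1OC1(C)C)OC(=O)/C(C)=C\C)[C@H]1C[C@H](Cl)[C@@](C)(O)[C@@H](O)[C@H]1OC(=O)/C(C)=C\C | target

**Step count.** Total: 18 steps. Longest linear sequence: 16 steps (1, 2, 5–18).

**Steps most likely to fail**

Step 5. The β-keto acid may lose CO2 before it has added to the acrolein, the acrolein may take up a second donor or polymerise, and the ketol may dehydrate. The fallback sets out from 5 and carries the activating group as a stable ester. Transesterification with allyl alcohol (toluene, reflux, DMAP cat.) gives allyl 4-[(4-methoxybenzyl)oxy]-3-oxobutanoate F1. F1 and 3, with K2CO3 (cat.) in MeCN and then DBU, undergo the Michael/aldol annulation in one operation to prop-2-enyl rac-5-(2,2-dimethoxyethyl)-4-hydroxy-3-[(4-methoxybenzyl)oxy]-2-oxocyclohexane-1-carboxylate F2. Pd(PPh3)4 and morpholine then remove the allyl ester with loss of CO2 (Tsuji decarboxylation), and the route is rejoined at 9.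

Step 6. The C6 alkoxide may trigger retro-aldol ring opening or be sulfonylated itself, and enolisation may stray toward C5. The fallback sets out from 9. Silylation (Et3SiOTf, 2,6-lutidine) gives the rac-triethylsilyl ether F3. KN(SiMe3)2 and PhNTf2 give the rac-enol triflate F4. MeMgBr with Fe(acac)3 gives the rac-methylcyclohexene silyl ether F5. Bu4NF/AcOH removes the silyl group and the route is rejoined at 11.

Step 10. Acylation of the hindered axial hydroxyl may be so slow that the activated angeloyl group isomerises to the E (tigloyl) form or is not transferred.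

**Further compounds**

F1 | step 5 | allyl 4-[(4-methoxybenzyl)oxy]-3-oxobutanoate | C=CCOC(=O)CC(=O)COCc1ccc(OC)cc1
F2 | step 5 | prop-2-enyl rac-5-(2,2-dimethoxyethyl)-4-hydroxy-3-[(4-methoxybenzyl)oxy]-2-oxocyclohexane-1-carboxylate (3,5-cis; C1 and C4 unassigned) | COC(OC)C[C@H]1CC(C(=O)OCC=C)C(=O)[C@@H](OCc2ccc(OC)cc2)C1O
F3 | step 6 | rac-(2,4-cis)-4-(2,2-dimethoxyethyl)-2-[(4-methoxybenzyl)oxy]-3-[(triethylsilyl)oxy]cyclohexan-1-one, both C3 epimers | COC(OC)C[C@H]1CCC(=O)[C@@H](OCc2ccc(OC)cc2)C1O[Si](CC)(CC)CC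
F4 | step 6 | rac-(4,6-cis)-4-(2,2-dimethoxyethyl)-6-[(4-methoxybenzyl)oxy]-5-[(triethylsilyl)oxy]cyclohex-1-en-1-yl trifluoromethanesulfonate, both C5 epimers | COC(OC)C[C@H]1CC=C(OS(=O)(=O)C(F)(F)F)[C@@H](OCc2ccc(OC)cc2)C1O[Si](CC)(CC)CC
F5 | step 6 | rac-(2,6-cis)-triethyl{[6-(2,2-dimethoxyethyl)-2-[(4-methoxybenzyl)oxy]-3-methylcyclohex-3-en-1-yl]oxy}silane, both C1 epimers | COC(OC)C[C@H]1CC=C(C)[C@@H](OCc2ccc(OC)cc2)C1O[Si](CC)(CC)CC
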